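A direct plan would tie the rings together as a spiro ketal: cyclohexane-1,4-dione A1 and 3,4-dihydroxyacetophenone A2 would give catechol ketal A3, twofold dehydrogenation quinone monoketal A4, opening with HBr bromo diaryl ether A5, Dakin oxidation triol A6, and fivefold bromination the target. Its weakest steps would be the bromide-triggered ketal opening, which would lack precedent and have to break one particular C–O bond; the final bromination, which would have to fill five positions yet spare the one next to the ether oxygen; and the dehydrogenation and Dakin steps, which would add length only to make and erase a cyclohexanone and an acetyl handle.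

The target is a dehydro-dimer of 2,3,5-tribromohydroquinone: O1 of one unit is bonded to C6, the only C–H carbon, of the other. The route rests on this O1(ring A)–C6(ring B) bond and forms it as the presumed biosynthesis would, by conjugate addition of the hydroquinone to its own quinone. In one redox-neutral operation the key step makes the diaryl ether and delivers ring B as the hydroquinone. All six bromines sit on the monomer beforehand, where their positions are unambiguous, so no late polybromination, no ketal opening and no handle that must be made and erased remain.

Key step: step 3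

Remark: the target has no stereocentre, and 2,5-dibromobenzene-1,4-diol is taken as a commercial starting material.

Step 1
Reactants: 1 2,5-dibromobenzene-1,4-diol
Product: 2 2,3,5-tribromobenzene-1,4-diol
Conditions: Br2 (1.0 equiv), AcOH, 20 → 50 °C
Reagents that add atoms: bromine, BrBr
Why: Electrophilic aromatic bromination ortho to a phenolic hydroxyl, in which the two free positions of 1 are equivalent so that only one tribromide can form, and the third bromine slows a fourth substitution.

Step 2
Reactants: 2 2,3,5-tribromobenzene-1,4-diol
Product: 3 2,3,5-tribromocyclohexa-2,5-diene-1,4-dione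
Conditions: Ag2O (1.5 equiv), Na2SO4, Et2O, 20 °C, dark
Reagents that add atoms: none
Why: Dehydrogenation of a hydroquinone to the p-benzoquinone by Ag2O, a standard oxidation that touches neither the bromines nor the ring C–H and, being run without water, keeps the electrophilic haloquinone away from oxygen nucleophiles.

Step 3
Reactants: 2 2,3,5-tribromobenzene-1,4-diol; 3 2,3,5-tribromocyclohexa-2,5-diene-1,4-dione
Product: 6 2,3,5-tribromo-6-(2,3,5-tribromo-4-hydroxyphenoxy)benzene-1,4-diol, via hydroxydienone adduct 4 (not isolated), via aryloxyquinone 5 (not isolated)
Conditions: 2 (2.0 equiv), Cs2CO3 (20 mol %), MeCN (degassed), 0 → 20 °C, argon, dark; then aq. Na2S2O4, 1 M HCl, EtOAc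
Reagents that add atoms: none
Why: Proposed new method: the carbonate turns part of 2 into its monophenoxides, and the O1 phenoxide adds in conjugate (oxa-Michael) fashion to C6 of 3, the only ring carbon of the quinone that carries hydrogen, to give the bromo enolate of hydroxydienone 4, which loses the C6 proton next to the C1 carbonyl and aromatises to ring B of 6, so that the reversible addition is pulled forward and the base is regenerated. The closest known reaction types are the addition of thiols, amines and hydrogen halides to the free position of halo-p-benzoquinones with retention of the halogens, and the displacement of halide from tetrahalo-p-benzoquinones by phenoxides. No ring is closed, and the single stereocentre of 4 (C6, racemic) is erased on aromatisation, so nothing has to be controlled there. The step needs O1 over O4 of 2, oxygen over carbon attack, and attack at C6–H of 3 instead of ipso attack at a C–Br carbon: O4 lies between two bromines and would have to build a tetra-ortho-substituted ether while O1 is the more basic and less hindered oxygen, the one ring C–H of 2 belongs to a ring deactivated by three bromines and the aprotic medium with a caesium counter-ion favours the oxygen, and C6 is the least hindered β-carbon of 3, whose adduct can aromatise without loss of bromide. Adduct 6 should be oxidised in part by 3 to quinone 5 with return of 2, but the excess of 2 reverses this as 3 is used up, and the Na2S2O4 wash reduces whatever 5 is left.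

Compound list
1 | 2,5-dibromobenzene-1,4-diol | Oc1cc(Br)c(O)cc1Br | starting material
2 | 2,3,5-tribromobenzene-1,4-diol | Oc1cc(Br)c(O)c(Br)c1Br | intermediate
3 | 2,3,5-tribromocyclohexa-2,5-diene-1,4-dione | O=C1C=C(Br)C(=O)C(Br)=C1Br | intermediate
4 | 2,3,5-tribromo-4-hydroxy-6-(2,3,5-tribromo-4-hydroxyphenoxy)cyclohexa-2,4-dien-1-one (racemic, not isolated) | O=C1C(Br)=C(Br)C(O)=C(Br)C1Oc2cc(Br)c(O)c(Br)c2Br | intermediate
5 | 2,3,5-tribromo-6-(2,3,5-tribromo-4-hydroxyphenoxy)cyclohexa-2,5-diene-1,4-dione (not isolated) | O=C1C(Br)=C(Br)C(=O)C(Oc2cc(Br)c(O)c(Br)c2Br)=C1Br | intermediate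
6 | 2,3,5-tribromo-6-(2,3,5-tribromo-4-hydroxyphenoxy)benzene-1,4-diol | Oc1c(Br)cc(Oc2c(O)c(Br)c(Br)c(O)c2Br)c(Br)c1Br | target

Total step count: 3. Longest linear sequence: 3 steps (1 → 2 → 3 → 6); 2 enters step 3 a second time as the nucleophile, and its excess should be recoverable.

Steps most likely to fail, the riskiest first:

For step 3, the phenoxide might attack a bromine-bearing carbon with loss of bromide, react through O4, or transfer an electron to the quinone so that semiquinone radicals end in oligomeric ethers. The fallback would give up the redox-neutral addition for the known displacement of halide from a tetrahaloquinone by a phenoxide that has only one free oxygen. It would set out from 2, which Br2 and then HNO3 in AcOH would take to 2,3,5,6-tetrabromocyclohexa-2,5-diene-1,4-dione F1. F1 in excess and commercial 2-bromo-4-methoxyphenol F2 with K2CO3 in MeCN would give 2,3,5-tribromo-6-(2-bromo-4-methoxyphenoxy)cyclohexa-2,5-diene-1,4-dione F3 by addition–elimination. Na2S2O4 would reduce it to 2,3,5-tribromo-6-(2-bromo-4-methoxyphenoxy)benzene-1,4-diol F4, and BBr3 in CH2Cl2 would cleave the methyl ether to 2,3,5-tribromo-6-(2-bromo-4-hydroxyphenoxy)benzene-1,4-diol F5. Br2 (3 equiv) in AcOH would then brominate the two positions ortho to the ring A hydroxyl and oxidise ring B, which comes back to the route at quinone 5; the Na2S2O4 treatment of step 3 would give 6.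

For step 1, bromination might run on to the tetrabromide while 1 remains, and partial oxidation might give quinhydrone-type mixtures that resist separation. The fallback would change from substitution on the arene to addition on the quinone. It would set out from 1, which Ag2O in Et2O would oxidise to 2,5-dibromocyclohexa-2,5-diene-1,4-dione F6. Slow addition of F6 to HBr (48% aq.) in AcOH would bring about the classical 1,4-addition of a hydrogen halide to a quinone, which places a single bromine because the adduct is a hydroquinone, and would come back to the route at 2.

For step 2, the oxidation might stop at the quinhydrone of 2 and 3, or adventitious water might attack the electrophilic quinone. The fallback would reach 3 without oxidising 2. It would set out from 1 by way of 2,5-dibromocyclohexa-2,5-diene-1,4-dione F6, made as above. Br2 in CHCl3 would add across one C=C of F6 to give 2,5,5,6-tetrabromocyclohex-2-ene-1,4-dione F7, and NaOAc in AcOH would eliminate HBr from F7 (the proton at C6 and a bromine from C5), which comes back to the route at 3.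

Further compounds
F1 | step 3 | 2,3,5,6-tetrabromocyclohexa-2,5-diene-1,4-dione | O=C1C(Br)=C(Br)C(=O)C(Br)=C1Br
F2 | step 3 | 2-bromo-4-methoxyphenol | COc1ccc(O)c(Br)c1
F3 | step 3 | 2,3,5-tribromo-6-(2-bromo-4-methoxyphenoxy)cyclohexa-2,5-diene-1,4-dione | COc1ccc(OC2=C(Br)C(=O)C(Br)=C(Br)C2=O)c(Br)c1
F4 | step 3 | 2,3,5-tribromo-6-(2-bromo-4-methoxyphenoxy)benzene-1,4-diol | COc1ccc(Oc2c(O)c(Br)c(Br)c(O)c2Br)c(Br)c1
F5 | step 3 | 2,3,5-tribromo-6-(2-bromo-4-hydroxyphenoxy)benzene-1,4-diol | Oc1ccc(Oc2c(O)c(Br)c(Br)c(O)c2Br)c(Br)c1
F6 | step 1 | 2,5-dibromocyclohexa-2,5-diene-1,4-dione | O=C1C=C(Br)C(=O)C=C1Br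
F7 | step 2 | 2,5,5,6-tetrabromocyclohex-2-ene-1,4-dione (racemic) | O=C1C(Br)=CC(=O)C(Br)(Br)C1Br
A1 | direct plan | cyclohexane-1,4-dione | O=C1CCC(=O)CC1
A2 | direct plan | 1-(3,4-dihydroxyphenyl)ethan-1-one | CC(=O)c1ccc(O)c(O)c1
A3 | direct plan | 5-acetylspiro[1,3-benzodioxole-2,1'-cyclohexan]-4'-one | CC(=O)c1ccc2OC3(CCC(=O)CC3)Oc2c1
A4 | direct plan | 5-acetylspiro[1,3-benzodioxole-2,1'-cyclohexa-2',5'-dien]-4'-one | CC(=O)c1ccc2OC3(C=CC(=O)C=C3)Oc2c1
A5 | direct plan | 1-[3-(2-bromo-4-hydroxyphenoxy)-4-hydroxyphenyl]ethan-1-one | CC(=O)c1ccc(O)c(Oc2ccc(O)cc2Br)c1
A6 | direct plan | 2-(2-bromo-4-hydroxyphenoxy)benzene-1,4-diol | Oc1ccc(O)c(Oc2ccc(O)cc2Br)c1
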